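**Retrosynthetic overview**

- Ring A is numbered C1 (bears C8H2OH), C2 (H), C3 and C4 (OH), C5 (Br), C6 (bears C7H2 to ring B). The plan rests on the C2–C3–C4–C5 segment with its vicinal oxygens at C3/C4, held between C1 and C6: it is a 1,2,3-trioxygenated butadiene, and C1/C6 are the two carbons of a 2-ynoate.
- The target is reached by C8 ester reduction, cleavage of three methyl ethers and C5 bromination of a ring A phenol ester. Its free C4–OH beside C3–OMe leaves C5 as the only activated position.
- That phenol ester comes from a [4+2] benzannulation of a 1,2-dimethoxy-3-silyloxydiene with a ring B butynoate, forming C1–C2 and C5–C6 with loss of methanol and the silyl group.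
- The diene comes from (Z)-1,2-dimethoxyethene and N-methoxy-N-methylacetamide; the ynoate comes from 3-bromo-4,5-dimethoxybenzaldehyde and methyl propiolate.
- Ring order: ring B is bought complete with its bromine; ring A is the only ring formed.

Key step: step 6

Remark: (Z)-1,2-dimethoxyethene is taken to be available as the single Z isomer (if only the cis/trans mixture is sold, it is separated by distillation first).

**Route**

Step 1
Reactants: 1 (Z)-1,2-dimethoxyethene; 2 N-methoxy-N-methylacetamide
Product: 5 (Z)-3,4-dimethoxybut-3-en-2-one, via vinyllithium 3 (not isolated), via lithium aminal alkoxide 4 (not isolated)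
Conditions: t-BuLi (1.05 equiv), THF, −78 °C, 30 min; then 2, −78 → −30 °C; inverse quench into cold 0.5 M HCl/Et2O
Reagents that add atoms: none
Why: α-Lithiation of an enol ether (the vinylic C–H next to oxygen is acidified by both methoxy groups) should give 3 with retention of alkene geometry, and Weinreb ketone synthesis through the chelated adduct 4 stops at the methyl ketone, the cold acidic inverse quench protonating the released amine before it can add to the β-methoxy enone.

Step 2
Reactants: 5 (Z)-3,4-dimethoxybut-3-en-2-one
Product: 6 (Z)-1,2-dimethoxy-3-(trimethylsilyloxy)buta-1,3-diene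
Conditions: Me3SiOTf, Et3N, Et2O, 0 °C; pentane, filtration, distillation (amine-free)
Reagents that add atoms: trimethylsilyl trifluoromethanesulfonate, C[Si](C)(C)OS(=O)(=O)C(F)(F)F
Why: Soft enolisation and O-silylation of the methyl ketone, the only enolisable position of 5, should give the 2-silyloxydiene without touching the C1=C2 geometry, as in the standard preparation of 1-alkoxy-3-silyloxybutadienes.

Step 3
Reactants: 7 3-bromo-4,5-dimethoxybenzaldehyde
Product: 8 (3-bromo-4,5-dimethoxyphenyl)methanol
Conditions: NaBH4, MeOH, 0 °C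
Reagents that add atoms: none
Why: Borohydride reduction of an aromatic aldehyde is chemoselective and leaves the aryl bromide and methyl ethers untouched.

Step 4
Reactants: 8 (3-bromo-4,5-dimethoxyphenyl)methanol
Product: 9 1-bromo-5-(bromomethyl)-2,3-dimethoxybenzene
Conditions: PBr3, CH2Cl2, 0 °C → rt
Reagents that add atoms: phosphorus tribromide, BrP(Br)Br
Why: Conversion of a benzylic alcohol into the bromide through its phosphite ester and SN2 displacement by bromide is reliable for electron-rich benzyl alcohols.

Step 5
Reactants: 9 1-bromo-5-(bromomethyl)-2,3-dimethoxybenzene; 10 methyl propiolate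
Product: 12 methyl 4-(3-bromo-4,5-dimethoxyphenyl)but-2-ynoate, via copper acetylide 11 (not isolated)
Conditions: 10 (1.5 equiv), CuI (10 mol %), K2CO3, n-Bu4NI, MeCN, rt
Reagents that add atoms: none
Why: Copper-catalysed C(sp)–C(sp3) coupling of a terminal alkyne with a benzyl halide, in which the monovalent copper acetylide 11 displaces the benzylic bromide (activated by iodide exchange) while the aryl bromide is inert, and the weak heterogeneous base at room temperature should limit isomerisation of the ynoate to the allenoate.

Step 6
Reactants: 6 (Z)-1,2-dimethoxy-3-(trimethylsilyloxy)buta-1,3-diene; 12 methyl 4-(3-bromo-4,5-dimethoxyphenyl)but-2-ynoate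
Product: 15 methyl 2-(3-bromo-4,5-dimethoxybenzyl)-4-hydroxy-5-methoxybenzoate, via cycloadduct 13 (not isolated), via aryl silyl ether 14 (not isolated)
Conditions: 6 (3 equiv), PhMe, 130 °C, sealed tube; then 1 M HCl, THF, rt
Reagents that add atoms: none
Why: This is a normal-demand, concerted but asynchronous [4+2] cycloaddition in which the unsubstituted CH2 terminus of 6 (future C5), made the most nucleophilic carbon by the 3-silyloxy group and through the diene by the 1-methoxy group, bonds to the β-carbon of 12 (future C6, carrying C7), while the methoxylated terminus (future C2) bonds to the ester-bearing α-carbon (future C1). The closest known reaction type is the cycloaddition of 1-alkoxy-3-silyloxybuta-1,3-dienes with propiolates and 2-alkynoates, whose 1,4-cyclohexadiene adducts aromatise by loss of alcohol, dienes with an added 2-acyloxy group being the nearest relatives of 6. Ring A is closed by the intermolecular cycloaddition itself, a four-carbon plus two-carbon union that makes C1–C2 and C5–C6 in one suprafacial event to give 13, which loses methanol (OMe from C2, H from C5) to give 14, and dilute acid then removes the silyl group to free the C4 phenol. No stereocentre remains, because the single sp3 stereocentre of 13 (C2) is erased on aromatisation. The step needs regioselectivity, which is secured by the matched polarisation (two donors converge on the CH2 terminus and only the cross-conjugated 2-methoxy group opposes) and by the Z geometry of 6, which turns the 1-methoxy group away from C3 so that the s-cis conformer is reachable. Amine-free, neutral heating keeps the acidic C7 methylene from isomerising 12 to the allenoate.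

Step 7
Reactants: 15 methyl 2-(3-bromo-4,5-dimethoxybenzyl)-4-hydroxy-5-methoxybenzoate
Product: 16 methyl 3-bromo-2-(3-bromo-4,5-dimethoxybenzyl)-4-hydroxy-5-methoxybenzoate
Conditions: NBS (1.0 equiv), CH2Cl2, −20 → 0 °C, dark
Reagents that add atoms: N-bromosuccinimide, O=C1CCC(=O)N1Br
Why: Electrophilic aromatic bromination directed by the free C4 phenol should go to C5, the only open ortho/para position (C3 carries OMe, C1 the ester), while ring B, which has no free hydroxyl and already carries bromine, reacts much more slowly under these mild ionic conditions.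

Step 8
Reactants: 16 methyl 3-bromo-2-(3-bromo-4,5-dimethoxybenzyl)-4-hydroxy-5-methoxybenzoate
Product: 17 methyl 3-bromo-2-(3-bromo-4,5-dihydroxybenzyl)-4,5-dihydroxybenzoate
Conditions: BBr3 (6 equiv), CH2Cl2, −78 → 0 °C; ice water
Reagents that add atoms: none
Why: Lewis acid cleavage of aryl methyl ethers (O-coordination to boron, then bromide attack on methyl) should remove all three methyl groups while the methyl ester survives at or below 0 °C, and doing it while C8 is still an ester means no benzylic electrophile is present that could alkylate ring B and close a 9,10-dihydroanthracene.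

Step 9
Reactants: 17 methyl 3-bromo-2-(3-bromo-4,5-dihydroxybenzyl)-4,5-dihydroxybenzoate
Product: 18 3-bromo-4-(3-bromo-4,5-dihydroxybenzyl)-5-(hydroxymethyl)benzene-1,2-diol (5-hydroxyisoavrainvilleol)
Conditions: i-Bu2AlH (8 equiv), THF, −78 °C → rt; aq. potassium sodium tartrate (KNaC4H4O6), degassed EtOAc, no MeOH
Reagents that add atoms: none
Why: Hydride reduction of the ester by excess i-Bu2AlH, after the four phenols have been taken up as soluble aluminium aryloxides, should give the C8 alcohol without touching the aryl bromides, and a near-neutral, methanol-free work-up protects the p-hydroxybenzyl alcohol from ionisation.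

**Compound list**

1 | (Z)-1,2-dimethoxyethene | CO/C=C\OC | starting material
2 | N-methoxy-N-methylacetamide | CON(C)C(C)=O | starting material
3 | (Z)-(1,2-dimethoxyvinyl)lithium | CO/C=C(\OC)[Li] | intermediate
4 | lithium (Z)-3,4-dimethoxy-2-[methoxy(methyl)amino]but-3-en-2-olate | CO/C=C(\OC)C(C)(O[Li])N(C)OC | intermediate
5 | (Z)-3,4-dimethoxybut-3-en-2-one | CO/C=C(\OC)C(C)=O | intermediate
6 | (Z)-1,2-dimethoxy-3-(trimethylsilyloxy)buta-1,3-diene | CO/C=C(\OC)C(=C)O[Si](C)(C)C | intermediate
7 | 3-bromo-4,5-dimethoxybenzaldehyde | COc1cc(C=O)cc(Br)c1OC | starting material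
8 | (3-bromo-4,5-dimethoxyphenyl)methanol | COc1cc(CO)cc(Br)c1OC | intermediate
9 | 1-bromo-5-(bromomethyl)-2,3-dimethoxybenzene | COc1cc(CBr)cc(Br)c1OC | intermediate
10 | methyl propiolate | C#CC(=O)OC | starting material
11 | methyl 3-cuprioprop-2-ynoate (monovalent copper acetylide of 10) | COC(=O)C#C[Cu] | intermediate
12 | methyl 4-(3-bromo-4,5-dimethoxyphenyl)but-2-ynoate | COC(=O)C#CCc1cc(OC)c(OC)c(Br)c1 | intermediate
13 | methyl 2-(3-bromo-4,5-dimethoxybenzyl)-5,6-dimethoxy-4-(trimethylsilyloxy)cyclohexa-1,4-diene-1-carboxylate (racemic) | COC(=O)C1=C(Cc2cc(OC)c(OC)c(Br)c2)CC(O[Si](C)(C)C)=C(OC)C1OC | intermediate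
14 | methyl 2-(3-bromo-4,5-dimethoxybenzyl)-5-methoxy-4-(trimethylsilyloxy)benzoate | COC(=O)c1cc(OC)c(O[Si](C)(C)C)cc1Cc1cc(OC)c(OC)c(Br)c1 | intermediate
15 | methyl 2-(3-bromo-4,5-dimethoxybenzyl)-4-hydroxy-5-methoxybenzoate | COC(=O)c1cc(OC)c(O)cc1Cc1cc(OC)c(OC)c(Br)c1 | intermediate
16 | methyl 3-bromo-2-(3-bromo-4,5-dimethoxybenzyl)-4-hydroxy-5-methoxybenzoate | COC(=O)c1cc(OC)c(O)c(Br)c1Cc1cc(OC)c(OC)c(Br)c1 | intermediate
17 | methyl 3-bromo-2-(3-bromo-4,5-dihydroxybenzyl)-4,5-dihydroxybenzoate | COC(=O)c1cc(O)c(O)c(Br)c1Cc1cc(O)c(O)c(Br)c1 | intermediate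
18 | 3-bromo-4-(3-bromo-4,5-dihydroxybenzyl)-5-(hydroxymethyl)benzene-1,2-diol (5-hydroxyisoavrainvilleol) | OCc1cc(O)c(O)c(Br)c1Cc1cc(O)c(O)c(Br)c1 | target

**Step count**

Total: 9 steps. Longest linear sequence: 7 steps (steps 3, 4, 5, 6, 7, 8, 9).

**Steps most likely to fail**

Step 6. The β-substituted ynoate is a sluggish dienophile, so cycloaddition may be outrun by thermal decomposition of the diene, by isomerisation of the ynoate to its allenoate through traces of base, or by erosion of regiocontrol. The fallback builds the diarylmethane by cross-coupling instead of by ring synthesis; it sets out from benzyl bromide 9 and comes back at 15.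
- Methyl 4-hydroxy-3-methoxybenzoate F1 is acetylated (Ac2O, pyridine) to methyl 4-acetoxy-3-methoxybenzoate F2.
- With the phenol masked, the methoxy group directs bromination para to itself (Br2, NaOAc, AcOH), giving methyl 4-acetoxy-2-bromo-5-methoxybenzoate F3.
- Miyaura borylation (bis(pinacolato)diboron, PdCl2(dppf), KOAc, dioxane, 85 °C) gives methyl 4-acetoxy-5-methoxy-2-(4,4,5,5-tetramethyl-1,3,2-dioxaborolan-2-yl)benzoate F4.
- Suzuki–Miyaura coupling of F4 with 9 (Pd(PPh3)4, K3PO4, PhMe, 80 °C) gives methyl 4-acetoxy-2-(3-bromo-4,5-dimethoxybenzyl)-5-methoxybenzoate F5; the benzylic C–Br bond of 9 should add to zerovalent palladium far faster than the hindered, electron-rich aryl C–Br bond.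
- Methanolysis of the acetate (K2CO3, MeOH, 0 °C) gives 15.

Step 1. The vinyllithium has lithium anti to the C2 methoxy group, so it may lose lithium methoxide to give methoxyacetylene, or metalation may be incomplete. The fallback avoids the vinyl anion. It sets out from none of the numbered compounds: purchased 1-methoxypropan-2-one F6 takes the place of 1 and 2, and the sequence comes back at enone 5.
- Condensation of F6 with N,N-dimethylformamide dimethyl acetal (neat, 100 °C) at the methoxy-bearing methylene gives (Z)-4-(dimethylamino)-3-methoxybut-3-en-2-one F7.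
- Exchange in methanolic HCl gives the keto acetal 3,4,4-trimethoxybutan-2-one F8.
- Acid-catalysed loss of methanol on distillation (cat. TsOH) gives 5, equilibrated towards the Z isomer.

Step 9. The aluminium tetra-aryloxide of 17 is a deactivated and possibly poorly soluble ester, so reduction may stall, and the free catechol benzyl alcohol may be lost on work-up through quinone methide formation or air oxidation. The fallback masks the phenols during the reduction; it sets out from 17 and comes back at 18.
- Silylation (t-BuMe2SiOTf, 2,6-lutidine, CH2Cl2) gives methyl 3-bromo-2-[3-bromo-4,5-bis(tert-butyldimethylsilyloxy)benzyl]-4,5-bis(tert-butyldimethylsilyloxy)benzoate F9.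
- i-Bu2AlH (CH2Cl2, −78 °C) reduces the now ordinary ester to {3-bromo-2-[3-bromo-4,5-bis(tert-butyldimethylsilyloxy)benzyl]-4,5-bis(tert-butyldimethylsilyloxy)phenyl}methanol F10.
- Et3N·3HF in THF (no methanol) removes the four silyl groups to give 18.

**Further compounds**

F1 | step 6 | methyl 4-hydroxy-3-methoxybenzoate | COC(=O)c1ccc(O)c(OC)c1
F2 | step 6 | methyl 4-acetoxy-3-methoxybenzoate | COC(=O)c1ccc(OC(C)=O)c(OC)c1
F3 | step 6 | methyl 4-acetoxy-2-bromo-5-methoxybenzoate | COC(=O)c1cc(OC)c(OC(C)=O)cc1Br
F4 | step 6 | methyl 4-acetoxy-5-methoxy-2-(4,4,5,5-tetramethyl-1,3,2-dioxaborolan-2-yl)benzoate | COC(=O)c1cc(OC)c(OC(C)=O)cc1B1OC(C)(C)C(C)(C)O1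
F5 | step 6 | methyl 4-acetoxy-2-(3-bromo-4,5-dimethoxybenzyl)-5-methoxybenzoate | COC(=O)c1cc(OC)c(OC(C)=O)cc1Cc1cc(OC)c(OC)c(Br)c1
F6 | step 1 | 1-methoxypropan-2-one | COCC(C)=O
F7 | step 1 | (Z)-4-(dimethylamino)-3-methoxybut-3-en-2-one | CN(C)/C=C(\OC)C(C)=O
F8 | step 1 | 3,4,4-trimethoxybutan-2-one (racemic) | COC(OC)C(OC)C(C)=O
F9 | step 9 | methyl 3-bromo-2-[3-bromo-4,5-bis(tert-butyldimethylsilyloxy)benzyl]-4,5-bis(tert-butyldimethylsilyloxy)benzoate | COC(=O)c1cc(O[Si](C)(C)C(C)(C)C)c(O[Si](C)(C)C(C)(C)C)c(Br)c1Cc1cc(O[Si](C)(C)C(C)(C)C)c(O[Si](C)(C)C(C)(C)C)c(Br)c1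
F10 | step 9 | {3-bromo-2-[3-bromo-4,5-bis(tert-butyldimethylsilyloxy)benzyl]-4,5-bis(tert-butyldimethylsilyloxy)phenyl}methanol | OCc1cc(O[Si](C)(C)C(C)(C)C)c(O[Si](C)(C)C(C)(C)C)c(Br)c1Cc1cc(O[Si](C)(C)C(C)(C)C)c(O[Si](C)(C)C(C)(C)C)c(Br)c1
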